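**Retrosynthetic overview**
- The target is released last by hydrogenolysis of its tetra-O-benzyl ether; no other adjustment follows the key step.
- The tetra-O-benzyl ketone is cut between the carbonyl carbon C3 and the methylene C4 of the heptane chain (numbered from the methoxylated ring). This gives 3-[3,4-bis(benzyloxy)-5-methoxyphenyl]propanal and 4-(but-3-en-1-yl)-1,2-bis(benzyloxy)benzene, joined by Rh-catalysed, chelation-assisted intermolecular hydroacylation: the formyl C–H adds across the terminal C4=C5 double bond.
- Enabling feature: C3 is a ketone carbon whose neighbour C4 starts an unbranched, unfunctionalised tetramethylene run C4–C7 ending at the catechol ring. C3 can therefore be an aldehyde carbon and C4 the CH2 end of a 1-alkene, with no activating group to remove.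
- The aldehyde comes from 5-hydroxyvanillin (benzylation, two-carbon Wittig homologation, conjugate transfer hydrogenation); the alkene comes from 3,4-bis(benzyloxy)benzyl chloride and allylmagnesium bromide.
- No ring is formed in the route: both benzene rings are bought with their oxygen pattern in place.

Key step: step 5

Assumption: 3,4-dihydroxy-5-methoxybenzaldehyde and 3,4-bis(benzyloxy)benzyl chloride are taken as purchasable. The target has no stereocentre; the only stereochemical element on the way is the E double bond of the enal, which is erased in step 3.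

Step 1
Reactants: 1 3,4-dihydroxy-5-methoxybenzaldehyde (5-hydroxyvanillin)
Product: 2 3,4-bis(benzyloxy)-5-methoxybenzaldehyde
Conditions: BnBr (2.3 equiv), K2CO3 (3 equiv), DMF, 60 °C
Reagents that add atoms: benzyl bromide, BrCc1ccccc1
Why: Williamson ether synthesis, in which both catechol phenoxides are alkylated by the benzylic bromide while the aldehyde is untouched, and benzyl is chosen because it should survive every later step and all four groups fall off together in the last one.

Step 2
Reactants: 2 3,4-bis(benzyloxy)-5-methoxybenzaldehyde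
Product: 3 (E)-3-[3,4-bis(benzyloxy)-5-methoxyphenyl]prop-2-enal
Conditions: Ph3P=CHCHO (1.2 equiv), toluene, 80 °C
Reagents that add atoms: (triphenylphosphoranylidene)acetaldehyde, O=CC=P(c1ccccc1)(c1ccccc1)c1ccccc1
Why: Wittig reaction with the stabilised formylmethylene ylide should give the two-carbon-extended enal directly, the E geometry following from the thermodynamically controlled addition of a stabilised ylide.

Step 3
Reactants: 3 (E)-3-[3,4-bis(benzyloxy)-5-methoxyphenyl]prop-2-enal
Product: 4 3-[3,4-bis(benzyloxy)-5-methoxyphenyl]propanal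
Conditions: Hantzsch ester (diethyl 2,6-dimethyl-1,4-dihydropyridine-3,5-dicarboxylate, 1.1 equiv), dibenzylammonium trifluoroacetate (10 mol %), THF, rt
Reagents that add atoms: none
Why: Iminium-catalysed transfer hydrogenation, in which the ammonium salt turns the enal into an iminium ion that takes hydride from the Hantzsch ester at the β-carbon only, so the C=C bond should be saturated while the aldehyde and the O-benzyl groups (which H2/Pd would remove) stay intact.

Step 4
Reactants: 5 4-(chloromethyl)-1,2-bis(benzyloxy)benzene (3,4-bis(benzyloxy)benzyl chloride)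
Product: 6 4-(but-3-en-1-yl)-1,2-bis(benzyloxy)benzene
Conditions: allylMgBr (1.5 equiv, Et2O), THF, 0 °C to rt
Reagents that add atoms: allylmagnesium bromide, C=CC[Mg]Br
Why: Grignard cross-coupling (substitution of an activated benzylic chloride by the allyl nucleophile, the standard route to 4-aryl-1-butenes) should install the terminal double bond that serves as the C4=C5 acceptor, with the aryl benzyl ethers inert.

Step 5
Reactants: 4 3-[3,4-bis(benzyloxy)-5-methoxyphenyl]propanal, 6 4-(but-3-en-1-yl)-1,2-bis(benzyloxy)benzene
Product: 9 1-[3,4-bis(benzyloxy)-5-methoxyphenyl]-7-[3,4-bis(benzyloxy)phenyl]heptan-3-one, via pyridyl aldimine 7 (not isolated), via pyridyl ketimine 8 (not isolated)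
Conditions: RhCl(PPh3)3 (5 mol %), 2-amino-3-picoline (Cc1cccnc1N, 40 mol %), PhCO2H (10 mol %), 6 (2 equiv), toluene, 120 °C, Ar, slow addition of 4; then 1 M HCl, THF, rt
Reagents that add atoms: water, O (hydrolysis of ketimine 8; the water lost when 7 forms is taken up again)
Why: Chelation-assisted Rh-catalysed intermolecular hydroacylation: 4 condenses with 2-amino-3-picoline to aldimine 7, whose pyridine nitrogen holds Rh(I) beside the imidoyl C–H, so oxidative addition gives a five-membered iminoacyl rhodium hydride that cannot decarbonylate. Alkene 6 inserts into Rh–H with rhodium on the terminal carbon, reductive elimination forms the C3–C4 bond as ketimine 8, and the water from the condensation hydrolyses 8 to 9 and returns the aminopicoline. The closest known reaction type is this same Rh/2-amino-3-picoline/benzoic acid hydroacylation of 1-alkenes with aldehydes, aliphatic ones included. No ring is closed and no stereocentre is made; the step is a pure addition in which all carbon atoms of 4 and 6 end in 9. The selectivity needed is linear (anti-Markovnikov) acyl delivery to C4, secured by the monosubstituted, unbranched double bond of 6 (rhodium goes to the unhindered CH2 end), together with C–H activation ahead of self-condensation, supported by keeping the enolisable aldehyde 4 dilute against an excess of 6.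

Step 6
Reactants: 9 1-[3,4-bis(benzyloxy)-5-methoxyphenyl]-7-[3,4-bis(benzyloxy)phenyl]heptan-3-one
Product: 10 1-(3,4-dihydroxy-5-methoxyphenyl)-7-(3,4-dihydroxyphenyl)heptan-3-one
Conditions: H2 (1 atm), 10% Pd/C, EtOAc–MeOH, rt; filtration under Ar
Reagents that add atoms: none
Why: Catalytic hydrogenolysis should cleave the four benzylic C–O bonds while the dialkyl ketone, the aryl methyl ether and the arenes are inert at 1 atm and room temperature, releasing the target without further adjustment.

**Compound list**
1 | 3,4-dihydroxy-5-methoxybenzaldehyde (5-hydroxyvanillin) | COc1cc(C=O)cc(O)c1O | starting material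
2 | 3,4-bis(benzyloxy)-5-methoxybenzaldehyde | COc1cc(C=O)cc(OCc2ccccc2)c1OCc1ccccc1 | intermediate
3 | (E)-3-[3,4-bis(benzyloxy)-5-methoxyphenyl]prop-2-enal | COc1cc(/C=C/C=O)cc(OCc2ccccc2)c1OCc1ccccc1 | intermediate
4 | 3-[3,4-bis(benzyloxy)-5-methoxyphenyl]propanal | COc1cc(CCC=O)cc(OCc2ccccc2)c1OCc1ccccc1 | intermediate
5 | 4-(chloromethyl)-1,2-bis(benzyloxy)benzene | ClCc1ccc(OCc2ccccc2)c(OCc2ccccc2)c1 | starting material
6 | 4-(but-3-en-1-yl)-1,2-bis(benzyloxy)benzene | C=CCCc1ccc(OCc2ccccc2)c(OCc2ccccc2)c1 | intermediate
7 | (E)-N-(3-methylpyridin-2-yl)-3-[3,4-bis(benzyloxy)-5-methoxyphenyl]propan-1-imine (pyridyl aldimine, not isolated) | COc1cc(CC/C=N/c2ncccc2C)cc(OCc2ccccc2)c1OCc1ccccc1 | intermediate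
8 | N-(3-methylpyridin-2-yl)-1-[3,4-bis(benzyloxy)-5-methoxyphenyl]-7-[3,4-bis(benzyloxy)phenyl]heptan-3-imine (pyridyl ketimine, C=N geometry not fixed, not isolated) | COc1cc(CCC(CCCCc2ccc(OCc3ccccc3)c(OCc3ccccc3)c2)=Nc2ncccc2C)cc(OCc2ccccc2)c1OCc1ccccc1 | intermediate
9 | 1-[3,4-bis(benzyloxy)-5-methoxyphenyl]-7-[3,4-bis(benzyloxy)phenyl]heptan-3-one | COc1cc(CCC(=O)CCCCc2ccc(OCc3ccccc3)c(OCc3ccccc3)c2)cc(OCc2ccccc2)c1OCc1ccccc1 | intermediate
10 | 1-(3,4-dihydroxy-5-methoxyphenyl)-7-(3,4-dihydroxyphenyl)heptan-3-one | COc1cc(CCC(=O)CCCCc2ccc(O)c(O)c2)cc(O)c1O | target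

**Step count and risks**
Total step count: 6. Longest linear sequence: 5 steps (steps 1, 2, 3, 5, 6).

Steps most likely to fail:

1. Step 5. What may go wrong: amine-promoted self-condensation of the enolisable aldehyde (through its imine and enamine) outrunning C–H activation, and rhodium-hydride migration of the terminal double bond of 6 towards the ring, which removes the reactive 1-alkene. The fallback sets out from 4 and 6 and comes back at 9, making the same C3–C4 bond by two-electron cross-coupling at the acid oxidation level. Aldehyde 4 would be oxidised (NaClO2, NaH2PO4, 2-methylbut-2-ene, t-BuOH/H2O) to 3-[3,4-bis(benzyloxy)-5-methoxyphenyl]propanoic acid F1. This would be converted (PhSH, DCC, DMAP, CH2Cl2) into S-phenyl 3-[3,4-bis(benzyloxy)-5-methoxyphenyl]propanethioate F2. Alkene 6 would be hydroborated (9-BBN, THF, rt; anti-Markovnikov, boron on the terminal carbon) to 9-{4-[3,4-bis(benzyloxy)phenyl]butyl}-9-borabicyclo[3.3.1]nonane F3, used in solution. Liebeskind–Srogl coupling of F2 with F3 (Pd(PPh3)4, copper(I) thiophene-2-carboxylate, Cs2CO3, THF, 45 °C) should then give 9.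

2. Step 2. What may go wrong: a second olefination of the product enal by the same ylide (over-homologation), and slow reaction of the electron-rich aldehyde. The fallback sets out from 2 and comes back at 4, bypassing 3. Horner–Wadsworth–Emmons olefination (triethyl phosphonoacetate, NaH, THF) should give ethyl (E)-3-[3,4-bis(benzyloxy)-5-methoxyphenyl]prop-2-enoate F4. Conjugate reduction with nickel boride (NaBH4, NiCl2·6H2O, EtOH/THF, 0 °C; benzyl ethers are expected to survive) should give ethyl 3-[3,4-bis(benzyloxy)-5-methoxyphenyl]propanoate F5. Partial reduction (DIBAL-H, CH2Cl2, −78 °C) should then give 4.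

3. Step 6. What may go wrong: stalling after partial debenzylation through catalyst poisoning by the polyphenol, slow reduction of the ketone on long exposure, and air oxidation of the catechol units during filtration. The fallback sets out from 9 and comes back at 10 by non-reductive Lewis-acid debenzylation with a cation scavenger (BCl3, pentamethylbenzene, CH2Cl2, −78 °C, cold methanol quench). It needs no metal and no hydrogen and should spare the aryl methyl ether and the ketone; it makes no new compound (F0).

**Further compounds**
F1 | step 5 | 3-[3,4-bis(benzyloxy)-5-methoxyphenyl]propanoic acid | COc1cc(CCC(=O)O)cc(OCc2ccccc2)c1OCc1ccccc1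
F2 | step 5 | S-phenyl 3-[3,4-bis(benzyloxy)-5-methoxyphenyl]propanethioate | COc1cc(CCC(=O)Sc2ccccc2)cc(OCc2ccccc2)c1OCc1ccccc1
F3 | step 5 | 9-{4-[3,4-bis(benzyloxy)phenyl]butyl}-9-borabicyclo[3.3.1]nonane | C(CCCc1ccc(OCc2ccccc2)c(OCc2ccccc2)c1)B1C2CCCC1CCC2
F4 | step 2 | ethyl (E)-3-[3,4-bis(benzyloxy)-5-methoxyphenyl]prop-2-enoate | CCOC(=O)/C=C/c1cc(OC)c(OCc2ccccc2)c(OCc2ccccc2)c1
F5 | step 2 | ethyl 3-[3,4-bis(benzyloxy)-5-methoxyphenyl]propanoate | CCOC(=O)CCc1cc(OC)c(OCc2ccccc2)c(OCc2ccccc2)c1
F0 | step 6 | none | none
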